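0.1563 M of product is where the north run stands at 32 h, from a charge of 0.400 M of each reactant, and I want to know where the rest went.

| flask | substrate | partner | time |
|---|---|---|---|
| north | 0.400 M | 0.400 M |  |
| south | 0.800 M | 0.400 M |  |
| north-east | 0.400 M | 1.20 M |  |
| east | 0.200 M | 0.200 M | 32 h |

| run | time / h | [product] / M |
|---|---|---|
| north run | 1.3 | 0.0627 |
| north run | 2.0 | 0.0811 |
| north run | 3.2 | 0.0999 |
| north run | 5.1 | 0.1172 |
| north run | 8.1 | 0.1328 |
| north run | 13 | 0.1437 |
| north run | 20 | 0.1481 |
| north run | 32 | 0.1563 |
| south run | 1.3 | 0.0995 |
| south run | 2.0 | 0.1208 |
| south run | 3.2 | 0.1417 |
| south run | 5.1 | 0.1602 |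
| south run | 8.1 | 0.1736 |
| south run | 13 | 0.1847 |
| south run | 20 | 0.1930 |
| south run | 32 | 0.1968 |
| north-east run | 1.3 | 0.1970 |
| north-east run | 2.0 | 0.2326 |
| north-east run | 3.2 | 0.2615 |
| north-east run | 5.1 | 0.2803 |
| north-east run | 8.1 | 0.2869 |
| north-east run | 13 | 0.2922 |
| north-east run | 20 | 0.2909 |
| north-east run | 32 | 0.2899 |

(scatter of a reading: 0.001 M)

- the exponent of [substrate] in the starting rate at the charge of the north run (at the point where two percent of the substrate have become product) (one fixed amount of product, the same in the runs compared)
- the exponent of [partner] in the starting rate at the charge of the north run (at the point where two percent of the substrate have become product)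
- product in the east run at 32 h, as a share of the substrate charged

- Overall: substrate + partner -> product.
- Constant volume, constant temperature.
- A reading of a species includes what of it is bound.
- An order is taken over about fifteen percent of the charge, up and down.

I follow the north run slowly. Over the first 1.3 h, product comes at 0.0482 M h⁻¹ on average. Between 5.1 h and 8.1 h it comes at 5.20 mM h⁻¹, far slower than at first, though c(product) has reached just 0.1328 M. At the end the readings creep. So I suppose substrate also leaves by a path making no product, second order in substrate. At fixed partner, each portion of substrate then goes forward with the share A/(A + c(substrate)). Summed over the run, with A held as one average value though partner falls, and the last reading taken as the end: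

c(product, end) = A · ln(1 + c(substrate, start)/A)

A stands on both sides, so I try a value, correct it by the mismatch over the slope, and put the answer back.

north, from 0.100 M: A = 0.0943 M

north-east, from 0.400 M: A = 0.465 M, then 0.473 M

A is the crossover level, the substrate concentration at which the forward path and the loss run equal, a selectivity factor with the unit of a concentration. North's A gives the south run 0.212 M, above its reading of 0.1968 M, which is still climbing. That is near enough for me to keep one A at both substrate charges, and on my supposition this makes the forward path first order in substrate, so I take an exponent of one. Across partner, A gives the exponent 1.47, and as my supposed loss holds no partner, I take this as my order in partner. For the east run, which I take as finished at 32 h: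

A = 0.0341 M, so c(product) = 0.0657 M, or 32.8%

The forecast gives 0.9 for the order in substrate, 1.3 for the order in partner and 26% for the east yield, and it writes that “Rates fall far faster than depletion explains”. Its yield is lower than mine, and it reads that fall in rate as inhibition by product.

The flask gives 1.0, 1.4 and 29.9%.

    2 partner ⇌ reagent dimer, settled at all times (2.860 M⁻¹)
    substrate + reagent dimer → product + partner (2.016 M⁻¹ h⁻¹)
    2 partner → lost reagent (0.1534 M⁻¹ h⁻¹)
    2 substrate → homo dimer (0.7452 M⁻¹ h⁻¹)

In the east run, taking away the conversion of 2 substrate into homo dimer lifts the yield from 29.9% to 55.6%, which is 37% of what is missing. Put back into the rule, with the simulated east yield read as an end value, one correction gives A of about 0.0286 M, lower than my 0.0341 M. In the south run, north's A gave 0.212 M for the end, above a quarter of the charge, and that run reaches 0.200 M at 48.7 h.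

Readings and results are calculated with constants of no real substance; scatter was added.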